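The ratio to carry through this flask is the odds at one fork: an electrophile molecule becomes target with the nucleophile, or it is lost by another way, here taken to run through the protic impurity.

- gamma: electrophile 0.050 M; nucleophile 0.10 M; protic impurity 0.038 M; run made earlier
- flask: electrophile 0.050 M; nucleophile 0.100 M; protic impurity 0.0250 M; time 30 h

gamma run (percent of the electrophile charged)

| time / h | electrophile / % | target / % |
|---|---|---|
| 0.417 | 88.3 | 4.2 |
| 1.00 | 75.1 | 9.4 |
| 2.00 | 60.2 | 16.6 |
| 3.00 | 48.8 | 20.0 |

(standard deviation of a reading: 0.5 percentage points)

- part of the electrophile that has reacted at 30 h
- share of the unused nucleophile that is free and not bound as protonated nucleophile, at 30 h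

1. In this reckoning, the odds at the start of a flask depend on the nucleophile charge over the impurity charge. Time and the electrophile charge do not enter. Proportion to the impurity is an assumption, since no earlier run varies it.

2. The remaining input is one gamma reading. Target at 0.417 h is smaller than at 1.00 h, so the same scatter of 0.5 percentage points weighs more there, and the later reading is used.

3. At 1.00 h, the readings give target over the electrophile lost otherwise as 0.606. Those odds, taken as starting odds and multiplied by impurity charge over nucleophile charge, give the selectivity factor 0.230, a reading with its scatter.

4. For the new flask, this reckoning estimates starting odds of 0.922, a target-route share of 48.0% at the start.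

The forecast gives 97.5% reacted and 90% free, reasoning “so binding is small”.

The flask gives 95.5% reacted and 61.7% free at 30 h.

    target ⇌ isomer of the product (K = 2.00, k = 0.0440 h⁻¹)
    electrophile + nucleophile ⇌ acid set free + target (K = 0.170, k = 1.20 M⁻¹ h⁻¹)
    electrophile + protic impurity → quenched substrate (k = 4.60 M⁻¹ h⁻¹)
    nucleophile + acid set free ⇌ protonated nucleophile, settled at all times (K = 3000 M⁻¹)

Protonated nucleophile in the flask stands at 0.0276 M and acid set free at 2.07 × 10⁻⁴ M; together they come close to target and isomer of the product together, 0.0278 M. The selectivity factor applied to the free nucleophile and protic impurity left in the flask at 30.0 h gives estimated odds of 2.02. For the neighbour flask charged with 0.17 M nucleophile, it gives starting odds of 1.57, and that neighbour ends with 31.5% quenched substrate, less than the 39.8% in the flask.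

The numbers in the tables stem from a simulated flask for an exercise.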